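**Retrosynthetic overview**

1. The target is 6α-angeloyloxy-1β,10α:4α,5β-diepoxygermacr-11(13)-en-8α,12-olide. Both oxiranes, the angelate and the C13 methylene are added last to a 6α,8α-dioxygenated (1(10)E,4E)-germacradiene that carries a C7 acetate arm.
2. Enabling feature: the lactone oxygen O8 is homoallylic to the latent (E)-C1=C10 alkene through the C9 methylene, O–C8–C9H2–C10(CH3)=C1H in ring A (the ten-membered carbocycle). This is the retron of a syn hydroalkylation of a methyl alkyne (C1≡C10–C14) by a terminal oxirane (C8–C9). Ring A is therefore closed at C9–C10 by a nickel-catalysed reductive epoxide–alkyne cyclisation, which also fixes the E geometry and frees O8.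
3. The open-chain epoxy-enyne gets its all-syn C6/C7/C8 triad from an Evans syn-aldol (C6–C7; (E)-3-methyloct-2-en-6-ynal plus a succinate imide), a chloromethyl ketone, a hydroxyl-directed syn reduction (C8) and oxirane closure.
4. Order of ring formation: temporary terminal oxirane (C8–C9), then ring A (key step), then ring B (γ-lactone, O8 onto C12), then the 1,10- and 4,5-oxiranes together in the last step.

Key step: step 11

Remark: germacrane numbering is used (ring A = C1–C10, C14 on C10, C15 on C4, C11–C13 = lactone arm on C7), and the ester on O6 is the (Z)-2-methylbut-2-enoate (angelate).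

**Route**

Step 1
Reactants: 1 pent-3-yn-1-ol
Product: 2 5-bromopent-2-yne
Conditions: CBr4, PPh3, CH2Cl2, 0 °C
Reagents that add atoms: tetrabromomethane BrC(Br)(Br)Br
Why: Appel bromination of the primary alcohol by SN2 displacement of the oxyphosphonium; no stereocentre is involved.

Step 2
Reactants: 2 5-bromopent-2-yne; 3 ethyl but-2-ynoate
Product: 5 ethyl (2E)-3-methyloct-2-en-6-ynoate, via pent-3-yn-1-ylmagnesium bromide 4 (not isolated)
Conditions: Mg, THF, rt; CuBr·SMe2 (1.0 equiv), −40 °C; 3, −78 °C; MeOH then aq NH4Cl, −78 °C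
Reagents that add atoms: none
Why: syn-carbocupration of the alkynoate by the Grignard-derived organocopper at low temperature, then protonation with retention, places the new chain cis to H and so should give the (E)-trisubstituted enoate that becomes C4=C5.

Step 3
Reactants: 5 ethyl (2E)-3-methyloct-2-en-6-ynoate
Product: 6 (2E)-3-methyloct-2-en-6-yn-1-ol
Conditions: DIBAL-H (iBu2AlH, 2.2 equiv), CH2Cl2, −78 °C
Reagents that add atoms: none
Why: 1,2-reduction of the α,β-unsaturated ester by the aluminium hydride gives the allylic alcohol without touching the alkyne or the alkene geometry.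

Step 4
Reactants: 6 (2E)-3-methyloct-2-en-6-yn-1-ol
Product: 7 (2E)-3-methyloct-2-en-6-ynal
Conditions: MnO2, CH2Cl2, rt
Reagents that add atoms: none
Why: MnO2 oxidises allylic alcohols selectively to enals under neutral conditions that keep the E geometry.

Step 5
Reactants: 8 4-tert-butoxy-4-oxobutanoic acid; 9 (4S)-4-benzyl-1,3-oxazolidin-2-one
Product: 11 tert-butyl 4-[(4S)-4-benzyl-2-oxo-1,3-oxazolidin-3-yl]-4-oxobutanoate, via mixed pivalic anhydride 10 (not isolated)
Conditions: t-BuCOCl, Et3N, THF, −20 °C; then LiCl, 9, −20 °C to rt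
Reagents that add atoms: none
Why: N-acylation of the Evans oxazolidinone through the mixed pivalic anhydride (LiCl/Et3N protocol); the auxiliary supplies the only stereocentre.

Step 6
Reactants: 11 tert-butyl 4-[(4S)-4-benzyl-2-oxo-1,3-oxazolidin-3-yl]-4-oxobutanoate; 7 (2E)-3-methyloct-2-en-6-ynal
Product: 13 tert-butyl (3S,4R,5E)-3-[(4S)-4-benzyl-2-oxo-1,3-oxazolidine-3-carbonyl]-4-hydroxy-6-methylundec-5-en-9-ynoate, via dibutylboron Z-enolate 12 (not isolated)
Conditions: Bu2BOTf, i-Pr2NEt, CH2Cl2, −78 to 0 °C; 7, −78 to 0 °C; pH 7 buffer, MeOH, H2O2, 0 °C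
Reagents that add atoms: none
Why: Evans syn-aldol reaction, in which the Z-boron enolate reacts through a closed chair transition state on the face left open by the (S)-benzyl auxiliary and so should set C7 and C6 (germacrane numbering) as the required syn pair.

Step 7
Reactants: 13 tert-butyl (3S,4R,5E)-3-[(4S)-4-benzyl-2-oxo-1,3-oxazolidine-3-carbonyl]-4-hydroxy-6-methylundec-5-en-9-ynoate
Product: 14 tert-butyl (3S,4R,5E)-4-hydroxy-3-[methoxy(methyl)carbamoyl]-6-methylundec-5-en-9-ynoate
Conditions: MeONHMe·HCl, AlMe3, CH2Cl2, −20 to 0 °C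
Reagents that add atoms: N,O-dimethylhydroxylamine hydrochloride CNOC.Cl
Why: Weinreb transamidation of the β-hydroxy imide with the aluminium amide releases the auxiliary, and the hindered tert-butyl ester is expected to stay intact.

Step 8
Reactants: 14 tert-butyl (3S,4R,5E)-4-hydroxy-3-[methoxy(methyl)carbamoyl]-6-methylundec-5-en-9-ynoate
Product: 15 tert-butyl (3S,4R,5E)-3-(chloroacetyl)-4-hydroxy-6-methylundec-5-en-9-ynoate
Conditions: ICH2Cl (3 equiv), MeLi·LiBr (3 equiv), THF, −78 °C; aq NH4Cl
Reagents that add atoms: chloroiodomethane ClCI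
Why: chloromethyllithium (carbenoid homologation) adds once to the Weinreb amide because the chelated tetrahedral intermediate persists until the quench, so the C7 centre next to the new ketone is not exposed to base.

Step 9
Reactants: 15 tert-butyl (3S,4R,5E)-3-(chloroacetyl)-4-hydroxy-6-methylundec-5-en-9-ynoate
Product: 17 tert-butyl (3S,4R,5E)-4-hydroxy-6-methyl-3-[(2R)-oxiran-2-yl]undec-5-en-9-ynoate, via chlorohydrin diol 16 (not isolated)
Conditions: Et2BOMe, THF/MeOH (4:1), −78 °C; NaBH4, −78 °C; then K2CO3, MeOH, 0 °C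
Reagents that add atoms: none
Why: Narasaka–Prasad reduction delivers hydride axially to the boron chelate of the β-hydroxy ketone and should set C8 1,3-syn to C6, and the chlorohydrin then closes (Williamson, 3-exo-tet) to the terminal oxirane without touching the C8–O bond.

Step 10
Reactants: 17 tert-butyl (3S,4R,5E)-4-hydroxy-6-methyl-3-[(2R)-oxiran-2-yl]undec-5-en-9-ynoate
Product: 18 tert-butyl (3R,4R,5E)-6-methyl-3-[(2R)-oxiran-2-yl]-4-(triisopropylsilyloxy)undec-5-en-9-ynoate
Conditions: TIPSOTf, 2,6-lutidine, CH2Cl2, −78 to −20 °C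
Reagents that add atoms: triisopropylsilyl trifluoromethanesulfonate CC(C)[Si](C(C)C)(C(C)C)OS(=O)(=O)C(F)(F)F
Why: silylation of the allylic alcohol with the silyl triflate and a hindered base; the triisopropylsilyl ether is chosen because it resists 1,3-migration and is a poor allylic leaving group towards zerovalent nickel.

Step 11
Reactants: 18 tert-butyl (3R,4R,5E)-6-methyl-3-[(2R)-oxiran-2-yl]-4-(triisopropylsilyloxy)undec-5-en-9-ynoate
Product: 20 tert-butyl 8α-hydroxy-6α-(triisopropylsilyloxy)-13-norgermacra-1(10)E,4E-dien-12-oate, via O8-diethylborinate 19 (not isolated)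
Conditions: Ni(cod)2 (20 mol %), PBu3 (40 mol %), Et3B (3 equiv), THF, slow addition of 18 to 0.005 M, 23 °C; aqueous work-up
Reagents that add atoms: none
Why: Proposed new method: zerovalent nickel is expected to add to the unhindered C9–O bond of the oxirane, the tethered methyl alkyne then inserts syn so that C9 bonds to C10 and nickel sits on C1, and Et3B hands an ethyl group to nickel (boron taking the C8 alkoxide) before β-hydride elimination and C–H reductive elimination release the alkene and ethene; the closest known reaction type is the nickel-catalysed reductive coupling of alkynes with epoxides, known intermolecularly for aryl alkynes and enynes and intramolecularly for small rings and a macrolactone, but not for a dialkyl alkyne closing a ten-membered carbocycle. Ring A closes in the endo mode with respect to both partners, so both alkyne carbons and both oxirane carbons end up in the ring and the oxygen stays exocyclic on C8. No new stereocentre is formed: C8 keeps the oxirane configuration because its C–O bond is never broken, and the 1(10)E geometry follows from syn addition of H and C9 across the alkyne. The step needs regioselectivity at the alkyne (C10 against C1), which the small methyl group and the preference for the ten-membered endocyclic over the nine-membered exocyclic ring should secure, and at the oxirane (C9 against C8), which the unsubstituted terminus secures. It also needs ring closure to outrun oligomerisation, secured by slow addition at high dilution, and chemoselectivity, secured by a precursor without acrylate, aldehyde or allylic ester (O6 is a silyl ether and C11–C12 a saturated tert-butyl ester).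

Step 12
Reactants: 20 tert-butyl 8α-hydroxy-6α-(triisopropylsilyloxy)-13-norgermacra-1(10)E,4E-dien-12-oate
Product: 21 6α-(triisopropylsilyloxy)-13-norgermacra-1(10)E,4E-dien-8α,12-olide
Conditions: KOtBu (0.3 equiv), THF, 0 °C
Reagents that add atoms: none
Why: alkoxide-catalysed intramolecular transesterification (5-exo-trig acyl substitution of O8 on C12) should close the trans-fused γ-lactone, with tert-butoxide regenerated as the turnover base.

Step 13
Reactants: 21 6α-(triisopropylsilyloxy)-13-norgermacra-1(10)E,4E-dien-8α,12-olide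
Product: 23 13-(dimethylamino)-6α-(triisopropylsilyloxy)-11βH,13-dihydrogermacra-1(10)E,4E-dien-8α,12-olide, via lithium enolate 22 (not isolated)
Conditions: LDA (LiN(i-Pr)2), THF, −78 °C; Eschenmoser's salt, −78 to 0 °C
Reagents that add atoms: N,N-dimethylmethyleneiminium iodide (Eschenmoser's salt) C=[N+](C)C.[I-]
Why: Mannich aminomethylation of the lactone enolate at C11, expected anti to the C6 branch; the new C11 centre is destroyed in the next step, so its configuration does not matter.

Step 14
Reactants: 23 13-(dimethylamino)-6α-(triisopropylsilyloxy)-11βH,13-dihydrogermacra-1(10)E,4E-dien-8α,12-olide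
Product: 25 6α-(triisopropylsilyloxy)germacra-1(10)E,4E,11(13)-trien-8α,12-olide, via trimethylammonium iodide 24 (not isolated)
Conditions: MeI, MeOH, rt; then aq NaHCO3, EtOAc, rt
Reagents that add atoms: none
Why: exhaustive N-methylation followed by Hofmann-type E1cB elimination through the acidic C11–H should give the exocyclic α-methylene lactone.

Step 15
Reactants: 25 6α-(triisopropylsilyloxy)germacra-1(10)E,4E,11(13)-trien-8α,12-olide
Product: 26 6α-hydroxygermacra-1(10)E,4E,11(13)-trien-8α,12-olide
Conditions: TBAF, AcOH, THF, 0 °C to rt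
Reagents that add atoms: none
Why: fluoride desilylation buffered with acetic acid, to spare the base-sensitive methylene lactone and the acid-sensitive 1,5-diene.

Step 16
Reactants: 26 6α-hydroxygermacra-1(10)E,4E,11(13)-trien-8α,12-olide; 27 angelic acid
Product: 29 6α-angeloyloxygermacra-1(10)E,4E,11(13)-trien-8α,12-olide, via mixed 2,4,6-trichlorobenzoic anhydride 28 (not isolated)
Conditions: 2,4,6-Cl3C6H2COCl, Et3N, toluene, rt; then 26, 70 °C
Reagents that add atoms: none
Why: Yamaguchi-type esterification through the mixed anhydride, run without a nucleophilic amine catalyst, should acylate the hindered 6α-hydroxyl while keeping the Z geometry of the angelate, and C6 is not touched.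

Step 17
Reactants: 29 6α-angeloyloxygermacra-1(10)E,4E,11(13)-trien-8α,12-olide
Product: 30 (1R,4R,5R,6S,7R,8S,10R)-6-angeloyloxy-1,10:4,5-diepoxygermacr-11(13)-en-12,8-olide
Conditions: mCPBA (2.5 equiv), NaHCO3, CH2Cl2, 0 °C to rt
Reagents that add atoms: 3-chloroperoxybenzoic acid OOC(=O)c1cccc(Cl)c1
Why: Prilezhaev epoxidation, in which the peracid should attack each electron-rich trisubstituted ring alkene from its outer face because the inner face is covered by the ring in the crossed (E,E)-cyclodecadiene conformation (for C4=C5 this is the face syn to O6), setting C1/C10 as 1β,10α and C4/C5 as 4α,5β, while the conjugated methylene lactone and angelate alkenes are too electron-poor to react.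

**Compound list**

1 | pent-3-yn-1-ol | CC#CCCO | starting material
2 | 5-bromopent-2-yne | CC#CCCBr | intermediate
3 | ethyl but-2-ynoate | CC#CC(=O)OCC | starting material
4 | pent-3-yn-1-ylmagnesium bromide | CC#CCC[Mg]Br | intermediate (not isolated)
5 | ethyl (2E)-3-methyloct-2-en-6-ynoate | CC#CCC/C(C)=C/C(=O)OCC | intermediate
6 | (2E)-3-methyloct-2-en-6-yn-1-ol | CC#CCC/C(C)=C/CO | intermediate
7 | (2E)-3-methyloct-2-en-6-ynal | CC#CCC/C(C)=C/C=O | intermediate
8 | 4-tert-butoxy-4-oxobutanoic acid (mono-tert-butyl succinate) | CC(C)(C)OC(=O)CCC(=O)O | starting material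
9 | (4S)-4-benzyl-1,3-oxazolidin-2-one | O=C1N[C@@H](Cc2ccccc2)CO1 | starting material
10 | 4-tert-butoxy-4-oxobutanoic pivalic anhydride | CC(C)(C)OC(=O)CCC(=O)OC(=O)C(C)(C)C | intermediate (not isolated)
11 | tert-butyl 4-[(4S)-4-benzyl-2-oxo-1,3-oxazolidin-3-yl]-4-oxobutanoate | CC(C)(C)OC(=O)CCC(=O)N1[C@@H](Cc2ccccc2)COC1=O | intermediate
12 | (Z)-dibutylboron enolate of 11 | CCCCB(CCCC)O/C(=C\CC(=O)OC(C)(C)C)N1[C@@H](Cc2ccccc2)COC1=O | intermediate (not isolated)
13 | tert-butyl (3S,4R,5E)-3-[(4S)-4-benzyl-2-oxo-1,3-oxazolidine-3-carbonyl]-4-hydroxy-6-methylundec-5-en-9-ynoate (syn-aldol; chain C3 = C7, C4 = C6) | CC(C)(C)OC(=O)C[C@@H]([C@H](O)/C=C(\C)CCC#CC)C(=O)N1[C@@H](Cc2ccccc2)COC1=O | intermediate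
14 | tert-butyl (3S,4R,5E)-4-hydroxy-3-[methoxy(methyl)carbamoyl]-6-methylundec-5-en-9-ynoate | CC(C)(C)OC(=O)C[C@@H]([C@H](O)/C=C(\C)CCC#CC)C(=O)N(C)OC | intermediate
15 | tert-butyl (3S,4R,5E)-3-(chloroacetyl)-4-hydroxy-6-methylundec-5-en-9-ynoate | CC(C)(C)OC(=O)C[C@@H]([C@H](O)/C=C(\C)CCC#CC)C(=O)CCl | intermediate
16 | tert-butyl (3S,4R,5E)-3-[(1R)-2-chloro-1-hydroxyethyl]-4-hydroxy-6-methylundec-5-en-9-ynoate (6,8-syn diol) | CC(C)(C)OC(=O)C[C@@H]([C@H](O)/C=C(\C)CCC#CC)[C@@H](O)CCl | intermediate (not isolated)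
17 | tert-butyl (3S,4R,5E)-4-hydroxy-6-methyl-3-[(2R)-oxiran-2-yl]undec-5-en-9-ynoate | CC(C)(C)OC(=O)C[C@@H]([C@H](O)/C=C(\C)CCC#CC)[C@@H]1CO1 | intermediate
18 | tert-butyl (3R,4R,5E)-6-methyl-3-[(2R)-oxiran-2-yl]-4-(triisopropylsilyloxy)undec-5-en-9-ynoate | CC(C)(C)OC(=O)C[C@@H]([C@H](O[Si](C(C)C)(C(C)C)C(C)C)/C=C(\C)CCC#CC)[C@@H]1CO1 | intermediate
19 | O8-diethylborinate of 20 | CC(C)(C)OC(=O)C[C@@H]1[C@@H](OB(CC)CC)C/C(C)=C/CC/C(C)=C/[C@H]1O[Si](C(C)C)(C(C)C)C(C)C | intermediate (not isolated)
20 | tert-butyl 8α-hydroxy-6α-(triisopropylsilyloxy)-13-norgermacra-1(10)E,4E-dien-12-oate (ring A; C7 carries CH2CO2tBu, 7α-H) | CC(C)(C)OC(=O)C[C@@H]1[C@@H](O)C/C(C)=C/CC/C(C)=C/[C@H]1O[Si](C(C)C)(C(C)C)C(C)C | intermediate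
21 | 6α-(triisopropylsilyloxy)-13-norgermacra-1(10)E,4E-dien-8α,12-olide (trans-fused lactone, 7α-H, 8β-H) | O=C1O[C@H]2C/C(C)=C/CC/C(C)=C/[C@@H](O[Si](C(C)C)(C(C)C)C(C)C)[C@@H]2C1 | intermediate
22 | lithium enolate of 21 | [Li]OC1=C[C@H]2[C@H](O[Si](C(C)C)(C(C)C)C(C)C)/C=C(\C)CC/C=C(\C)C[C@@H]2O1 | intermediate (not isolated)
23 | 13-(dimethylamino)-6α-(triisopropylsilyloxy)-11βH,13-dihydrogermacra-1(10)E,4E-dien-8α,12-olide (expected C11 epimer; the other converges) | CN(C)C[C@H]1C(=O)O[C@H]2C/C(C)=C/CC/C(C)=C/[C@@H](O[Si](C(C)C)(C(C)C)C(C)C)[C@H]12 | intermediate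
24 | N-methyl iodide (trimethylammonium salt) of 23 | C[N+](C)(C)C[C@H]1C(=O)O[C@H]2C/C(C)=C/CC/C(C)=C/[C@@H](O[Si](C(C)C)(C(C)C)C(C)C)[C@H]12.[I-] | intermediate (not isolated)
25 | 6α-(triisopropylsilyloxy)germacra-1(10)E,4E,11(13)-trien-8α,12-olide | C=C1C(=O)O[C@H]2C/C(C)=C/CC/C(C)=C/[C@@H](O[Si](C(C)C)(C(C)C)C(C)C)[C@H]12 | intermediate
26 | 6α-hydroxygermacra-1(10)E,4E,11(13)-trien-8α,12-olide | C=C1C(=O)O[C@H]2C/C(C)=C/CC/C(C)=C/[C@@H](O)[C@H]12 | intermediate
27 | angelic acid, (2Z)-2-methylbut-2-enoic acid | C/C=C(/C)C(=O)O | starting material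
28 | angelic 2,4,6-trichlorobenzoic anhydride | C/C=C(/C)C(=O)OC(=O)c1c(Cl)cc(Cl)cc1Cl | intermediate (not isolated)
29 | 6α-angeloyloxygermacra-1(10)E,4E,11(13)-trien-8α,12-olide | C=C1C(=O)O[C@H]2C/C(C)=C/CC/C(C)=C/[C@@H](OC(=O)/C(C)=C\C)[C@H]12 | intermediate
30 | (1R,4R,5R,6S,7R,8S,10R)-6-angeloyloxy-1,10:4,5-diepoxygermacr-11(13)-en-12,8-olide (1β,10α- and 4α,5β-oxiranes, 6α-ester, trans 8α,12-lactone) | C=C1C(=O)O[C@H]2C[C@@]3(C)O[C@@H]3CC[C@@]3(C)O[C@@H]3[C@@H](OC(=O)/C(C)=C\C)[C@H]12 | target

**Step count**

Total: 17 steps. Longest linear sequence: 16 steps (steps 1–4, then 6–17).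

**Steps most likely to fail, with fallbacks**

1. Step 11 (proposed new method). Closure of the strained (E,E)-cyclodecadiene may be slow, so oligomerisation, isomerisation of the oxirane, or C–C bond formation at C1 (nine-membered ring with an exocyclic alkene) could take over. The fallback sets out from 18 and returns at 20. It forms the same C9–C10 bond by an established aldehyde–alkyne ring closure and removes the surplus oxygen afterwards.
   - Neutral hydrolysis of the terminal oxirane with the matched (salen)Co(OAc) catalyst (the acetate of the trivalent cobalt complex of N,N'-bis(3,5-di-tert-butylsalicylidene)cyclohexane-1,2-diamine) in wet THF would give the 8,9-diol F1.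
   - TESOTf/2,6-lutidine would give the bis(triethylsilyl) ether F2.
   - Swern oxidation, which turns a primary triethylsilyl ether directly into the aldehyde, would give the α-silyloxy aldehyde F3.
   - Nickel-catalysed reductive macrocyclisation of the ynal (Ni(cod)2, IMes, Et3SiH, high dilution) would give the ten-membered 8,9-bis(silyl ether) F4 with the 1(10)E alkene; both C9 epimers converge.
   - TBAF/AcOH at 0 °C, which leaves the triisopropylsilyl ether in place, would free the 8,9-diol F5.
   - Carbonyldiimidazole would give the alkenyl cyclic carbonate F6.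
   - Palladium-catalysed formate hydrogenolysis (Pd2(dba)3, PBu3, HCO2H/Et3N) would remove the C9 oxygen and return 20. With alkenyl oxiranes and alkenyl cyclic carbonates this reaction ionises the allylic C–O bond, delivers hydride to that carbon and leaves a homoallylic alcohol with the alkene in place.

2. Step 17. Attack at the 4,5-alkene next to the bulky, electron-withdrawing allylic ester may be sluggish or unselective, and a mono-epoxide that lingers may undergo acid-triggered transannular cyclisation. The fallback sets out from 26 and returns at 30. It epoxidises before acylation so that the free 6α-hydroxyl directs the oxidant. mCPBA (2.2 equiv, NaHCO3) on 26 would give the diepoxy alcohol F7, and angeloylation under the conditions of step 16 would give 30. Hydroxyl-directed delivery to C4=C5 should follow the threo preference of allylic alcohols whose alkene carries a cis substituent (C15), which is the same outer face; C1=C10 reacts from its open face.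

3. Step 12. Under alkoxide conditions a 1,3-O-to-O silyl shift followed by lactonisation through O6 could compete, or acyl substitution at the hindered tert-butyl ester could stall. The fallback sets out from 20 and returns at 21. It unmasks the carboxyl group without base: TMSOTf/2,6-lutidine cleaves the tert-butyl ester to the silyl ester, mild methanolysis gives the hydroxy acid F8, and carbodiimide lactonisation (EDC·HCl, DMAP, Steglich conditions) closes ring B.

**Further compounds**

F1 | step 11 | 8,9-diol from hydrolysis of 18 (tert-butyl ester, 6-OTIPS, alkyne intact) | CC(C)(C)OC(=O)C[C@@H]([C@H](O[Si](C(C)C)(C(C)C)C(C)C)/C=C(\C)CCC#CC)[C@@H](O)CO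
F2 | step 11 | 8,9-bis(triethylsilyl) ether of F1 | CC(C)(C)OC(=O)C[C@@H]([C@H](O[Si](C(C)C)(C(C)C)C(C)C)/C=C(\C)CCC#CC)[C@@H](O[Si](CC)(CC)CC)CO[Si](CC)(CC)CC
F3 | step 11 | C9 aldehyde with 8-OTES and 6-OTIPS (open-chain ynal) | CC(C)(C)OC(=O)C[C@@H]([C@H](O[Si](C(C)C)(C(C)C)C(C)C)/C=C(\C)CCC#CC)[C@@H](O[Si](CC)(CC)CC)C=O
F4 | step 11 | tert-butyl 8α,9-bis(triethylsilyloxy)-6α-(triisopropylsilyloxy)-13-norgermacra-1(10)E,4E-dien-12-oate (C9 epimers) | CC(C)(C)OC(=O)C[C@@H]1[C@@H](O[Si](CC)(CC)CC)C(O[Si](CC)(CC)CC)/C(C)=C/CC/C(C)=C/[C@H]1O[Si](C(C)C)(C(C)C)C(C)C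
F5 | step 11 | tert-butyl 8α,9-dihydroxy-6α-(triisopropylsilyloxy)-13-norgermacra-1(10)E,4E-dien-12-oate (C9 epimers) | CC(C)(C)OC(=O)C[C@@H]1[C@@H](O)C(O)/C(C)=C/CC/C(C)=C/[C@H]1O[Si](C(C)C)(C(C)C)C(C)C
F6 | step 11 | 8,9-cyclic carbonate of F5 | CC(C)(C)OC(=O)C[C@@H]1[C@H]2OC(=O)OC2/C(C)=C/CC/C(C)=C/[C@H]1O[Si](C(C)C)(C(C)C)C(C)C
F7 | step 17 | 6α-hydroxy-1β,10α:4α,5β-diepoxygermacr-11(13)-en-8α,12-olide | C=C1C(=O)O[C@H]2C[C@@]3(C)O[C@@H]3CC[C@@]3(C)O[C@@H]3[C@@H](O)[C@H]12
F8 | step 12 | 8α-hydroxy-6α-(triisopropylsilyloxy)-13-norgermacra-1(10)E,4E-dien-12-oic acid | OC(=O)C[C@@H]1[C@@H](O)C/C(C)=C/CC/C(C)=C/[C@H]1O[Si](C(C)C)(C(C)C)C(C)C
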